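**Overview**

- Retrosynthesis first removes the periphery: the C1–C10 oxirane goes back to the E-alkene, the esters are cut at O3–acyl and O8–acyl, C13 is taken off C11, and the lactone is opened at O6–C12.
- Enabling feature: in the ten-membered ring C1–C10 the (masked) C1=C10 alkene lies 1,5 to the C6–C7 bond, with oxygen on C6 and on C8. A transannular C1–C6 bond would turn C1–C6 (C15 on C4) plus C9/C10/C14 into an isopropenyl-cyclohexenol of the carvone type carrying a C7=C8 enol ether on C6.
- Key cuts: C8–C9 (made while C1–C6 breaks, anionic oxy-Cope 6→10 ring expansion) and C6–C7 (alkenyllithium plus enone).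
- Forward order of rings: carvone six-membered ring (future C1–C6) → temporary seven-membered dioxepine from butenediol (C7, C8, C11, C12), joined at C6–C7 → ten-membered carbocycle by ring expansion → γ-lactone O6–C12 → side-chain oxirane attached with its acid → C1–C10 oxirane last.
- Stereochemistry: the carvone centre (future C1) sets C3 (Luche reduction, Mitsunobu inversion) and the C6 carbinol (anti addition), then is transferred through a chair transition state to C8. C7 comes from peripheral protonation, C6 from 8-OH-directed reduction, C1/C10 from peripheral peracid attack, and the side-chain centres from Sharpless epoxidation.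

Key step: step 12

Remark: from step 11 on, germacrane numbering is used (ring C1–C10, lactone carbons C11–C13, C14 on C10, C15 on C4; β = upper face of the usual drawing). The two oxirane centres of 6 are transient, so their assignment does not affect the outcome.

**Route**

Step 1
Reactants: 1 (R)-(−)-carvone
Product: 2 (1R,5R)-cis-carveol
Conditions: NaBH4, CeCl3·7H2O, MeOH, −20 to 0 °C
Reagents that add atoms: none
Why: Luche reduction gives clean 1,2-reduction of the enone, and axial hydride delivery to the half-chair that keeps the isopropenyl group equatorial places the new hydroxyl cis to that group.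

Step 2
Reactants: 2 (1R,5R)-cis-carveol
Product: 3 (1S,5R)-trans-carveyl 4-nitrobenzoate
Conditions: 4-nitrobenzoic acid, PPh3, DIAD, THF, 0 °C to rt
Reagents that add atoms: 4-nitrobenzoic acid, O=C(O)c1ccc(cc1)[N+](=O)[O-]
Why: Mitsunobu reaction, in which SN2 displacement of the oxyphosphonium by the carboxylate inverts the carbinol carbon so that the oxygen (the future O3) ends trans to the isopropenyl group.

Step 3
Reactants: 3 (1S,5R)-trans-carveyl 4-nitrobenzoate
Product: 4 (1S,5R)-trans-carveol
Conditions: K2CO3 (catalytic), MeOH, rt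
Reagents that add atoms: none
Why: Base-catalysed transesterification of the activated aryl ester with methanol frees the alcohol without touching the stereocentre.

Step 4
Reactants: 4 (1S,5R)-trans-carveol
Product: 5 (1S,5R)-trans-carveol tert-butyldimethylsilyl ether
Conditions: TBSCl, imidazole, DMF, rt
Reagents that add atoms: tert-butyldimethylsilyl chloride, CC(C)(C)[Si](C)(C)Cl
Why: Standard silylation of a secondary allylic alcohol, giving an ether that withstands organolithium reagents, KH and mild acid and can be removed late with fluoride.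

Step 5
Reactants: 5 (1S,5R)-trans-carveol tert-butyldimethylsilyl ether
Product: 6 ring epoxide of 5 (oxirane oxygen anti to the silyloxy group)
Conditions: mCPBA (1 equiv), NaHCO3, CH2Cl2, 0 °C
Reagents that add atoms: 3-chloroperoxybenzoic acid, OOC(=O)c1cccc(Cl)c1
Why: Prilezhaev epoxidation, in which the trisubstituted ring alkene outpaces the 1,1-disubstituted isopropenyl alkene and the pseudoaxial allylic silyloxy group steers the peracid to the opposite face.

Step 6
Reactants: 6 ring epoxide of 5
Product: 9 6-(tert-butyldimethylsilyloxy)-p-mentha-2,8-dien-1-ol (tertiary allylic alcohol), via hydroxy selenide 7 (not isolated), via selenoxide 8 (not isolated)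
Conditions: PhSeSePh, NaBH4, EtOH, reflux; then 30% H2O2, pyridine, THF, 0 °C to rt
Reagents that add atoms: none
Why: Trans-diaxial (Fürst–Plattner) opening of the epoxide by benzeneselenolate at the secondary carbon followed by selenoxide syn-elimination, which can only run away from the hydrogen-free carbinol carbon and so places the alkene between the future C5 and C6.

Step 7
Reactants: 9 6-(tert-butyldimethylsilyloxy)-p-mentha-2,8-dien-1-ol
Product: 10 (4S,6R)-4-(tert-butyldimethylsilyloxy)-3-methyl-6-(prop-1-en-2-yl)cyclohex-2-en-1-one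
Conditions: pyridinium chlorochromate (C5H5NH)[CrO3Cl], 4 Å molecular sieves, CH2Cl2, rt
Reagents that add atoms: pyridinium chlorochromate, [O-][Cr](=O)(=O)Cl.c1cc[nH+]cc1
Why: Babler–Dauben oxidative 1,3-transposition, in which the tertiary chromate ester undergoes a [3,3] shift and the resulting secondary allylic chromate is oxidised, placing the carbonyl at the future C6 next to the isopropenyl-bearing carbon without touching either stereocentre.

Step 8
Reactants: 11 cis-2-butene-1,4-diol
Product: 12 2,2-dimethyl-4,7-dihydro-1,3-dioxepine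
Conditions: 2,2-dimethoxypropane, p-TsOH (catalytic), CH2Cl2, rt
Reagents that add atoms: 2,2-dimethoxypropane, COC(C)(C)OC
Why: Acid-catalysed transketalisation of the cis-1,4-diol, driven by loss of methanol, closes the seven-membered acetonide.

Step 9
Reactants: 12 2,2-dimethyl-4,7-dihydro-1,3-dioxepine
Product: 13 2,2-dimethyl-4,5-dihydro-1,3-dioxepine
Conditions: KOt-Bu (catalytic), DMSO, 50 °C
Reagents that add atoms: none
Why: Base-mediated prototropic isomerisation of an allyl ether to the conjugated enol ether, which in this symmetric ring can give only one product.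

Step 10
Reactants: 13 2,2-dimethyl-4,5-dihydro-1,3-dioxepine
Product: 15 6-bromo-2,2-dimethyl-4,5-dihydro-1,3-dioxepine, via trans-dibromide 14 (not isolated)
Conditions: Br2, CH2Cl2, −78 °C; then Et3N, −78 °C to rt
Reagents that add atoms: bromine, BrBr
Why: Electrophilic bromine addition to the enol ether followed by amine-induced loss of HBr from the α-bromo ether through the oxocarbenium ion gives the β-bromo enol ether, the same sequence that converts dihydropyran into 5-bromo-3,4-dihydro-2H-pyran.

Step 11
Reactants: 15 6-bromo-2,2-dimethyl-4,5-dihydro-1,3-dioxepine; 10 (4S,6R)-4-(tert-butyldimethylsilyloxy)-3-methyl-6-(prop-1-en-2-yl)cyclohex-2-en-1-one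
Product: 17 1-(2,2-dimethyl-4,5-dihydro-1,3-dioxepin-6-yl)-4-(tert-butyldimethylsilyloxy)-3-methyl-6-(prop-1-en-2-yl)cyclohex-2-en-1-ol (dioxepinyl trans to isopropenyl), via lithiodioxepine 16 (not isolated)
Conditions: t-BuLi (2 equiv), Et2O, −78 °C; then 10 in THF, −78 °C; H2O quench, product used without chromatography
Reagents that add atoms: none
Why: Bromine–lithium exchange gives a cyclic β-lithio enol ether that cannot eliminate, and its 1,2-addition to the hindered enone should occur on the face opposite the adjacent equatorial isopropenyl group (equatorial-type attack on the half-chair), setting the C6 carbinol with the two alkenyl groups trans.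

Step 12
Reactants: 17 1-(2,2-dimethyl-4,5-dihydro-1,3-dioxepin-6-yl)-4-(tert-butyldimethylsilyloxy)-3-methyl-6-(prop-1-en-2-yl)cyclohex-2-en-1-ol
Product: 20 3β-(tert-butyldimethylsilyloxy)-8β,12-(isopropylidenedioxy)-13-norgermacra-1(10)E,4Z-dien-6-one (7α-H), via potassium alkoxide 18 (not isolated), via potassium enolate 19 (not isolated)
Conditions: KH, 18-crown-6, THF, 0 °C to rt; then transfer into AcOH/THF at −78 °C
Reagents that add atoms: none
Why: KH converts 17 into the potassium alkoxide 18, whose oxyanion at C6 loosens the adjacent, doubly allylic C1–C6 bond so that a concerted [3,3]-sigmatropic shift across C9=C10–C1–C6–C7=C8 makes C8–C9 as C1–C6 breaks, with the enolate 19 as the energetic sink (anionic oxy-Cope rearrangement; closest known reaction type: ring expansion of trans-1,2-dialkenylcyclohexanols to cyclodec-5-enones, here with a β-oxygenated cycloalkenyl partner). The ten-membered carbocycle is thus not closed end to end but grows out of the six-membered ring by insertion of C7–C10, through a chair-shaped six-centre array in which the ring bonds C1–C2 and C6–C5 are both equatorial (trans-decalin-like) and the oxyanion is axial. C8 is controlled by that chair together with the enol ether geometry: since O8 and C11 are tied cis in the dioxepine, O8 is trans to C6 and must sit equatorial, and with the C1 and C6 configurations fixed in steps 1–11 this exposes the face of C8 that gives the 8β-oxygen, while the equatorial C2 becomes the E C1=C10 alkene and the cyclohexene hands on its cis C4=C5 bond. C7 is controlled in the quench: 19 is an E ring enolate whose inner face looks across the ring at C1=C10, so acetic acid at −78 °C should protonate from outside, anti to the new C8–C9 bond, giving H7 cis to H8 (7α-H, cis-fused dioxepane). The selectivities required are chair over boat and participation of the exocyclic dioxepinyl alkene instead of the ring C4=C5 alkene, and both are secured by the trans-diequatorial placement of the two alkenyl groups, which holds C9 over C8 and far from C4. Ejection of O8 from the β-alkoxy enolate is the side reaction to suppress: the acetal ring holds the C8–O8 bond close to the enolate plane, where overlap is poor, and the enolate is kept no longer than needed before the cold inverse quench.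

Step 13
Reactants: 20 3β-(tert-butyldimethylsilyloxy)-8β,12-(isopropylidenedioxy)-13-norgermacra-1(10)E,4Z-dien-6-one
Product: 21 3β-(tert-butyldimethylsilyloxy)-8β,12-dihydroxy-13-norgermacra-1(10)E,4Z-dien-6-one
Conditions: AcOH/THF/H2O (3:1:1), rt
Reagents that add atoms: none
Why: Acetal hydrolysis, in which the seven-membered acetonide of a 1,4-diol is far more labile than the secondary TBS ether and aqueous rather than methanolic acid avoids methyl ketal formation at the γ-hydroxy ketone.

Step 14
Reactants: 21 3β-(tert-butyldimethylsilyloxy)-8β,12-dihydroxy-13-norgermacra-1(10)E,4Z-dien-6-one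
Product: 22 3β-(tert-butyldimethylsilyloxy)-13-norgermacra-1(10)E,4Z-diene-6α,8β,12-triol
Conditions: Me4NBH(OAc)3, MeCN/AcOH (1:1), −30 °C
Reagents that add atoms: none
Why: Evans–Saksena reduction, in which the 8β-hydroxyl exchanges onto boron and hydride is delivered intramolecularly to the β face of the C6 carbonyl, giving the 6α-alcohol (1,3-anti to O8) with 1,2-selectivity on the enone.

Step 15
Reactants: 22 3β-(tert-butyldimethylsilyloxy)-13-norgermacra-1(10)E,4Z-diene-6α,8β,12-triol
Product: 24 3β-(tert-butyldimethylsilyloxy)-8β-hydroxy-13-norgermacra-1(10)E,4Z-dien-12,6α-olide, via lactol 23 (not isolated)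
Conditions: TEMPO (catalytic), PhI(OAc)2, CH2Cl2, rt
Reagents that add atoms: none
Why: Oxoammonium-mediated oxidative lactonisation, in which the primary alcohol is oxidised selectively, the aldehyde is captured by the 6α-hydroxyl that lies anti to C11 across C6–C7 (a trans ring fusion the ten-membered ring accommodates, whereas closure onto the 8β-hydroxyl would need a nearly eclipsed C7–C8 bond), and the lactol is oxidised on to the trans 6,12-lactone.

Step 16
Reactants: 24 3β-(tert-butyldimethylsilyloxy)-8β-hydroxy-13-norgermacra-1(10)E,4Z-dien-12,6α-olide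
Product: 25 3β-(tert-butyldimethylsilyloxy)-8β-(triethylsilyloxy)-13-norgermacra-1(10)E,4Z-dien-12,6α-olide
Conditions: Et3SiCl, imidazole, DMF, 0 °C
Reagents that add atoms: triethylsilyl chloride, CC[Si](Cl)(CC)CC
Why: Silylation of the only free hydroxyl removes the acidic proton and the risk of translactonisation before the lactone is enolised.

Step 17
Reactants: 25 3β-(tert-butyldimethylsilyloxy)-8β-(triethylsilyloxy)-13-norgermacra-1(10)E,4Z-dien-12,6α-olide
Product: 26 13-(dimethylamino)-3β-(tert-butyldimethylsilyloxy)-8β-(triethylsilyloxy)germacra-1(10)E,4Z-dien-12,6α-olide (C11 epimers)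
Conditions: LiN(iPr)2, THF, −78 °C; then N,N-dimethylmethyleneiminium iodide (Eschenmoser's salt), −78 to 0 °C
Reagents that add atoms: N,N-dimethylmethyleneiminium iodide, C=[N+](C)C.[I-]
Why: Mannich reaction of the lactone lithium enolate with the preformed iminium salt brings in C13, and the configuration created at C11 is irrelevant because it is removed in the next step.

Step 18
Reactants: 26 13-(dimethylamino)-3β-(tert-butyldimethylsilyloxy)-8β-(triethylsilyloxy)germacra-1(10)E,4Z-dien-12,6α-olide
Product: 28 3β-(tert-butyldimethylsilyloxy)-8β-(triethylsilyloxy)germacra-1(10)E,4Z,11(13)-trien-12,6α-olide, via ammonium iodide 27 (not isolated)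
Conditions: MeI, THF/MeOH, rt; then NaHCO3 (aq), CH2Cl2, rt
Reagents that add atoms: none
Why: Quaternisation of the amine followed by E1cB (Hofmann-type) loss of trimethylamine under mild bicarbonate conditions gives the exocyclic α-methylene lactone.

Step 19
Reactants: 28 3β-(tert-butyldimethylsilyloxy)-8β-(triethylsilyloxy)germacra-1(10)E,4Z,11(13)-trien-12,6α-olide
Product: 29 3β-(tert-butyldimethylsilyloxy)-8β-hydroxygermacra-1(10)E,4Z,11(13)-trien-12,6α-olide
Conditions: HF·pyridine, pyridine, THF, 0 °C
Reagents that add atoms: none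
Why: Buffered HF·pyridine cleaves a triethylsilyl ether much faster than a secondary TBS ether, and the acidic, non-nucleophilic medium spares the Michael acceptor.

Step 20
Reactants: 30 angelic acid
Product: 31 (Z)-2-methylbut-2-en-1-ol
Conditions: LiAlH4, Et2O, 0 °C
Reagents that add atoms: none
Why: Hydride reduction of the carboxylate proceeds in 1,2 fashion and leaves the trisubstituted Z-alkene unreduced and unisomerised.

Step 21
Reactants: 31 (Z)-2-methylbut-2-en-1-ol
Product: 32 (2R,3S)-2,3-epoxy-2-methylbutan-1-ol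
Conditions: Ti(OiPr)4, D-(−)-diethyl tartrate, t-BuOOH, 4 Å molecular sieves, CH2Cl2, −20 °C
Reagents that add atoms: tert-butyl hydroperoxide, CC(C)(C)OO
Why: Sharpless asymmetric epoxidation, in which the D-(−)-tartrate titanium complex delivers oxygen to the alkene face that gives the (2R,3S)-epoxy alcohol while the cis relation of the C3 methyl and the CH2OH group is carried over from the Z-alkene.

Step 22
Reactants: 32 (2R,3S)-2,3-epoxy-2-methylbutan-1-ol
Product: 33 (2S,3S)-2,3-epoxy-2-methylbutanoic acid
Conditions: RuCl3·xH2O (catalytic), NaIO4, MeCN/EtOAc/H2O, 0 °C to rt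
Reagents that add atoms: water, O
Why: RuO4 generated in situ oxidises the primary alcohol through the aldehyde hydrate to the acid without opening the oxirane, and the descriptor at C2 changes from R to S only because of the new substituent priority.

Step 23
Reactants: 33 (2S,3S)-2,3-epoxy-2-methylbutanoic acid; 29 3β-(tert-butyldimethylsilyloxy)-8β-hydroxygermacra-1(10)E,4Z,11(13)-trien-12,6α-olide
Product: 35 3β-(tert-butyldimethylsilyloxy)-8β-[(2S,3S)-2,3-epoxy-2-methylbutanoyloxy]germacra-1(10)E,4Z,11(13)-trien-12,6α-olide, via mixed anhydride 34 (not isolated)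
Conditions: 2,4,6-trichlorobenzoyl chloride, Et3N, toluene, rt; then 29, DMAP, toluene, rt
Reagents that add atoms: none
Why: Yamaguchi esterification, in which DMAP attacks the less shielded aliphatic carbonyl of the mixed anhydride and transfers the α-quaternary, non-enolisable epoxy acyl group to the hindered 8β-hydroxyl without disturbing either stereocentre of the acid.

Step 24
Reactants: 35 3β-(tert-butyldimethylsilyloxy)-8β-[(2S,3S)-2,3-epoxy-2-methylbutanoyloxy]germacra-1(10)E,4Z,11(13)-trien-12,6α-olide
Product: 36 3β-hydroxy-8β-[(2S,3S)-2,3-epoxy-2-methylbutanoyloxy]germacra-1(10)E,4Z,11(13)-trien-12,6α-olide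
Conditions: HF·pyridine, THF, 0 °C to rt
Reagents that add atoms: none
Why: Fluoride-driven cleavage of the allylic TBS ether under acidic, non-basic conditions that leave the ester-deactivated oxirane, the ester and the α-methylene lactone intact.

Step 25
Reactants: 36 3β-hydroxy-8β-[(2S,3S)-2,3-epoxy-2-methylbutanoyloxy]germacra-1(10)E,4Z,11(13)-trien-12,6α-olide; 37 isovaleryl chloride
Product: 38 3β-(3-methylbutanoyloxy)-8β-[(2S,3S)-2,3-epoxy-2-methylbutanoyloxy]germacra-1(10)E,4Z,11(13)-trien-12,6α-olide
Conditions: pyridine, DMAP (catalytic), CH2Cl2, 0 °C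
Reagents that add atoms: none
Why: Nucleophile-catalysed acylation of the only free hydroxyl with an unhindered acid chloride proceeds with retention at C3.

Step 26
Reactants: 38 3β-(3-methylbutanoyloxy)-8β-[(2S,3S)-2,3-epoxy-2-methylbutanoyloxy]germacra-1(10)E,4Z,11(13)-trien-12,6α-olide
Product: 39 target CNP0167461.1 (1β,10α-epoxide of 38)
Conditions: mCPBA (1 equiv), NaHCO3, CH2Cl2, 0 °C
Reagents that add atoms: 3-chloroperoxybenzoic acid, OOC(=O)c1cccc(Cl)c1
Why: Prilezhaev epoxidation picks the strained, electron-rich E C1=C10 alkene over the C4=C5 alkene (flanked by two allylic acyloxy groups) and the electron-poor C11=C13 alkene, and attack on the outer face of the lactone-locked conformer with C14 up should give the 1β,10α-oxirane.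

**Compound list**

1 | (R)-(−)-carvone, (5R)-2-methyl-5-(prop-1-en-2-yl)cyclohex-2-en-1-one | CC1=CC[C@H](CC1=O)C(C)=C | starting material
2 | (1R,5R)-cis-carveol | CC1=CC[C@H](C[C@H]1O)C(C)=C | intermediate
3 | (1S,5R)-trans-carveyl 4-nitrobenzoate | CC1=CC[C@H](C[C@@H]1OC(=O)c2ccc(cc2)[N+](=O)[O-])C(C)=C | intermediate
4 | (1S,5R)-trans-carveol | CC1=CC[C@H](C[C@@H]1O)C(C)=C | intermediate
5 | (1S,5R)-trans-carveol tert-butyldimethylsilyl ether | CC1=CC[C@H](C[C@@H]1O[Si](C)(C)C(C)(C)C)C(C)=C | intermediate
6 | ring epoxide of 5, oxirane oxygen anti to OTBS and on the face of the isopropenyl group | C[C@]12O[C@H]1C[C@H](C[C@@H]2O[Si](C)(C)C(C)(C)C)C(C)=C | intermediate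
7 | hydroxy selenide: tertiary alcohol at the methyl-bearing carbon, PhSe on the neighbouring carbon trans to OH | C[C@]1(O)[C@H]([Se]c2ccccc2)C[C@H](C[C@@H]1O[Si](C)(C)C(C)(C)C)C(C)=C | intermediate
8 | selenoxide of 7 (selenium configuration undefined) | C[C@]1(O)[C@H]([Se](=O)c2ccccc2)C[C@H](C[C@@H]1O[Si](C)(C)C(C)(C)C)C(C)=C | intermediate
9 | 6-(tert-butyldimethylsilyloxy)-p-mentha-2,8-dien-1-ol, tertiary OH anti to OTBS, OTBS trans to isopropenyl | C[C@]1(O)C=C[C@H](C[C@@H]1O[Si](C)(C)C(C)(C)C)C(C)=C | intermediate
10 | (4S,6R)-4-(tert-butyldimethylsilyloxy)-3-methyl-6-(prop-1-en-2-yl)cyclohex-2-en-1-one | O=C1C=C(C)[C@@H](O[Si](C)(C)C(C)(C)C)C[C@@H]1C(C)=C | intermediate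
11 | cis-2-butene-1,4-diol | OC/C=C\CO | starting material
12 | 2,2-dimethyl-4,7-dihydro-1,3-dioxepine | CC1(C)OCC=CCO1 | intermediate
13 | 2,2-dimethyl-4,5-dihydro-1,3-dioxepine | CC1(C)OCCC=CO1 | intermediate
14 | trans-4,5-dibromo-2,2-dimethyl-1,3-dioxepane (racemic, one enantiomer drawn) | Br[C@@H]1OC(C)(C)OCC[C@H]1Br | intermediate
15 | 6-bromo-2,2-dimethyl-4,5-dihydro-1,3-dioxepine | BrC1=COC(C)(C)OCC1 | intermediate
16 | (2,2-dimethyl-4,5-dihydro-1,3-dioxepin-6-yl)lithium | [Li]C1=COC(C)(C)OCC1 | intermediate
17 | 1-(2,2-dimethyl-4,5-dihydro-1,3-dioxepin-6-yl)-4-(tert-butyldimethylsilyloxy)-3-methyl-6-(prop-1-en-2-yl)cyclohex-2-en-1-ol; dioxepinyl and OTBS on one face, OH and isopropenyl on the other | O[C@]1(C2=COC(C)(C)OCC2)C=C(C)[C@@H](O[Si](C)(C)C(C)(C)C)C[C@@H]1C(C)=C | intermediate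
18 | potassium alkoxide of 17 | [K+].[O-][C@]1(C2=COC(C)(C)OCC2)C=C(C)[C@@H](O[Si](C)(C)C(C)(C)C)C[C@@H]1C(C)=C | intermediate
19 | potassium enolate (C6–O⁻, E C6=C7 in the ten-membered ring, 8β-O in the dioxepane) | [K+].[O-]/C1=C2/CCOC(C)(C)O[C@@H]2C/C(C)=C/C[C@H](O[Si](C)(C)C(C)(C)C)/C(C)=C\1 | intermediate
20 | 3β-(tert-butyldimethylsilyloxy)-8β,12-(isopropylidenedioxy)-13-norgermacra-1(10)E,4Z-dien-6-one, 7α-H | O=C1/C=C(/C)[C@@H](O[Si](C)(C)C(C)(C)C)C/C=C(\C)C[C@H]2OC(C)(C)OCC[C@@H]12 | intermediate
21 | 3β-(tert-butyldimethylsilyloxy)-8β,12-dihydroxy-13-norgermacra-1(10)E,4Z-dien-6-one | O=C1/C=C(/C)[C@@H](O[Si](C)(C)C(C)(C)C)C/C=C(\C)C[C@@H](O)[C@H]1CCO | intermediate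
22 | 3β-(tert-butyldimethylsilyloxy)-13-norgermacra-1(10)E,4Z-diene-6α,8β,12-triol | O[C@@H]1/C=C(/C)[C@@H](O[Si](C)(C)C(C)(C)C)C/C=C(\C)C[C@@H](O)[C@H]1CCO | intermediate
23 | 6α,12-lactol of 22 (anomeric mixture) | C1C(O)O[C@@H]2/C=C(/C)[C@@H](O[Si](C)(C)C(C)(C)C)C/C=C(\C)C[C@@H](O)[C@@H]12 | intermediate
24 | 3β-(tert-butyldimethylsilyloxy)-8β-hydroxy-13-norgermacra-1(10)E,4Z-dien-12,6α-olide | C1C(=O)O[C@@H]2/C=C(/C)[C@@H](O[Si](C)(C)C(C)(C)C)C/C=C(\C)C[C@@H](O)[C@@H]12 | intermediate
25 | 8-O-triethylsilyl ether of 24 | C1C(=O)O[C@@H]2/C=C(/C)[C@@H](O[Si](C)(C)C(C)(C)C)C/C=C(\C)C[C@@H](O[Si](CC)(CC)CC)[C@@H]12 | intermediate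
26 | 13-(dimethylamino) lactone (C11 epimers, C11 undefined) | CN(C)CC1C(=O)O[C@@H]2/C=C(/C)[C@@H](O[Si](C)(C)C(C)(C)C)C/C=C(\C)C[C@@H](O[Si](CC)(CC)CC)[C@@H]12 | intermediate
27 | 13-(trimethylammonio) lactone iodide | C[N+](C)(C)CC1C(=O)O[C@@H]2/C=C(/C)[C@@H](O[Si](C)(C)C(C)(C)C)C/C=C(\C)C[C@@H](O[Si](CC)(CC)CC)[C@@H]12.[I-] | intermediate
28 | 3β-(tert-butyldimethylsilyloxy)-8β-(triethylsilyloxy)germacra-1(10)E,4Z,11(13)-trien-12,6α-olide | C=C1C(=O)O[C@@H]2/C=C(/C)[C@@H](O[Si](C)(C)C(C)(C)C)C/C=C(\C)C[C@@H](O[Si](CC)(CC)CC)[C@@H]12 | intermediate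
29 | 3β-(tert-butyldimethylsilyloxy)-8β-hydroxygermacra-1(10)E,4Z,11(13)-trien-12,6α-olide | C=C1C(=O)O[C@@H]2/C=C(/C)[C@@H](O[Si](C)(C)C(C)(C)C)C/C=C(\C)C[C@@H](O)[C@@H]12 | intermediate
30 | angelic acid, (Z)-2-methylbut-2-enoic acid | C/C=C(/C)C(=O)O | starting material
31 | (Z)-2-methylbut-2-en-1-ol | C/C=C(/C)CO | intermediate
32 | (2R,3S)-2,3-epoxy-2-methylbutan-1-ol (CH2OH and C3 methyl cis) | OC[C@@]1(C)O[C@H]1C | intermediate
33 | (2S,3S)-2,3-epoxy-2-methylbutanoic acid (epoxyangelic acid) | OC(=O)[C@@]1(C)O[C@H]1C | intermediate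
34 | mixed anhydride of 33 with 2,4,6-trichlorobenzoic acid | Clc1cc(Cl)c(C(=O)OC(=O)[C@@]2(C)O[C@H]2C)c(Cl)c1 | intermediate
35 | 3β-(tert-butyldimethylsilyloxy)-8β-[(2S,3S)-2,3-epoxy-2-methylbutanoyloxy]germacra-1(10)E,4Z,11(13)-trien-12,6α-olide | C=C1C(=O)O[C@@H]2/C=C(/C)[C@@H](O[Si](C)(C)C(C)(C)C)C/C=C(\C)C[C@@H](OC(=O)[C@@]3(C)O[C@H]3C)[C@@H]12 | intermediate
36 | 3β-hydroxy-8β-[(2S,3S)-2,3-epoxy-2-methylbutanoyloxy]germacra-1(10)E,4Z,11(13)-trien-12,6α-olide | C=C1C(=O)O[C@@H]2/C=C(/C)[C@@H](O)C/C=C(\C)C[C@@H](OC(=O)[C@@]3(C)O[C@H]3C)[C@@H]12 | intermediate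
37 | isovaleryl chloride, 3-methylbutanoyl chloride | CC(C)CC(=O)Cl | starting material
38 | 3β-(3-methylbutanoyloxy)-8β-[(2S,3S)-2,3-epoxy-2-methylbutanoyloxy]germacra-1(10)E,4Z,11(13)-trien-12,6α-olide | C=C1C(=O)O[C@@H]2/C=C(/C)[C@@H](OC(=O)CC(C)C)C/C=C(\C)C[C@@H](OC(=O)[C@@]3(C)O[C@H]3C)[C@@H]12 | intermediate
39 | CNP0167461.1: 1β,10α-epoxy-3β-(3-methylbutanoyloxy)-8β-[(2S,3S)-2,3-epoxy-2-methylbutanoyloxy]germacra-4Z,11(13)-dien-12,6α-olide | C=C1C(=O)O[C@@H]2/C=C(/C)[C@@H](OC(=O)CC(C)C)C[C@H]3O[C@]3(C)C[C@@H](OC(=O)[C@@]3(C)O[C@H]3C)[C@@H]12 | target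

**Step count and risks**

Total step count: 26 steps (7 to enone 10, 3 to bromodioxepine 15, 3 to acid 33, 13 after the fragments meet).
Longest linear sequence: 20 steps, from 1 to 39 (steps 1–7, 11–19, 23–26).

Steps most likely to fail, riskiest first:

1. Step 12. The potassium enolate may expel the C8 oxygen (E1cB opening of the acetal) while it waits at ambient temperature, or the quench may protonate C7 without facial control. Fallback: from 17 the rearrangement is run in the same way, but the enolate is not protonated. Me3SiCl/Et3N is added at −78 °C as soon as the rearrangement is complete, which converts it into the neutral trimethylsilyl enol ether F1 (C6–OSiMe3, C6=C7). F1 can be purified, and C7 is then protonated in a separate operation by buffered protodesilylation (Bu4NF/AcOH, THF, −78 °C), where the proton source can be chosen for peripheral delivery. This returns to 20.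

2. Step 15. The aldehyde from the primary alcohol may be captured by the wrong hydroxyl (closure onto O8 to the cis 8,12-lactone), or the allylic 6-hydroxyl may be oxidised. Fallback: from 21 both hydroxyls are silylated (Et3SiCl, imidazole) to the bis-triethylsilyl ether F2. With O8 blocked, the C6 ketone is reduced under reagent control with (R)-2-methyl-CBS-oxazaborolidine and catecholborane (toluene, −78 °C), assuming the alkenyl arm acts as the larger group, to the 6α-alcohol F3. The primary triethylsilyl ether is then removed selectively (PPTS, MeOH/CH2Cl2, −10 °C) to give the 6α,12-diol F4, in which O6 is the only hydroxyl able to capture the aldehyde. TEMPO/PhI(OAc)2 then gives 25 directly, so the route is rejoined after step 16.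

3. Step 6. The selenolate must approach the secondary oxirane carbon syn-axial to the silyloxy group, so the opening may be slow or take the wrong course, and the peroxide may epoxidise the isopropenyl group. Fallback: from 5 the ring methylene next to the isopropenyl-bearing carbon, the only unfunctionalised allylic CH2 of the ring alkene, is oxidised directly to the enone with CrO3·3,5-dimethylpyrazole (CH2Cl2, −20 °C). This reaches 10 in one operation, replaces steps 5–7 and makes no new compound (F0).

**Further compounds**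

F1 | step 12 | trimethylsilyl enol ether of 20 (C6–OSiMe3, E C6=C7, 8β-O) | C[Si](C)(C)O/C1=C2/CCOC(C)(C)O[C@@H]2C/C(C)=C/C[C@H](O[Si](C)(C)C(C)(C)C)/C(C)=C\1
F2 | step 15 | 8,12-bis-O-triethylsilyl ether of 21 | O=C1/C=C(/C)[C@@H](O[Si](C)(C)C(C)(C)C)C/C=C(\C)C[C@@H](O[Si](CC)(CC)CC)[C@H]1CCO[Si](CC)(CC)CC
F3 | step 15 | 6α-alcohol from F2 | O[C@@H]1/C=C(/C)[C@@H](O[Si](C)(C)C(C)(C)C)C/C=C(\C)C[C@@H](O[Si](CC)(CC)CC)[C@H]1CCO[Si](CC)(CC)CC
F4 | step 15 | 6α,12-diol with 8β-triethylsilyloxy group | O[C@@H]1/C=C(/C)[C@@H](O[Si](C)(C)C(C)(C)C)C/C=C(\C)C[C@@H](O[Si](CC)(CC)CC)[C@H]1CCO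
F0 | step 6 | none | none
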